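**Plan**

1. Retrosynthesis first removes two MOM ethers, then undoes one metathesis event at three olefins: the C3=C4 bond of the 2,2-dimethylpyran ring fused to ring B and the two C=CMe2 bonds of the side chains on C6 and C8. This leads back to a 6,8-diallyl flavanone with a vinyl group on C3' and a 1,1-dimethylallyl ether on the C4' oxygen.
2. The next cuts are the C2–C1' bond (asymmetric conjugate arylation of a chromone by an arylboronic acid) and the C6–allyl and C8–allyl bonds (double aromatic Claisen rearrangement of a 5,7-bis(allyl ether)).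
3. Forward: the ring B boronic acid is made in 4 steps from 5-bromo-2-hydroxybenzaldehyde, and rings A and C in 3 steps from 5,7-dihydroxychromone as a 6,8-diallyl-5,7-bis(MOM) chromone. Their union gives the chromanone; the pyran ring on ring B is closed last, the prenyl groups arise in the same flask, and MOM removal ends the route.
4. Enabling feature: the vinyl carbon on C3' and the CH=CH2 of the O–CMe2 group on the C4' oxygen are ortho neighbours on ring B, so their olefins are held within reach for a six-membered closure (gem-dimethyl effect). The allyl groups on C6 and C8 of ring A are meta to each other and far from ring B, so they can only undergo cross-metathesis.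
5. Stereochemistry: the only stereocentre, C2 (S), is set by the chiral rhodium catalyst in the fragment union. All later steps are neutral or mildly acidic, so the flavanone ring is not opened and C2 is not scrambled.

Key step: step 9

Assumption: the (S)-configured biaryl bisphosphine is taken to deliver the aryl group to the face of the chromone C2=C3 bond that gives the 2S flavanone, by analogy with 2-cyclohexenone, where the (S)-ligand gives the (S)-3-aryl ketone (which maps onto 2S here); if a first run showed the opposite sense, the (R)-ligand would be used with no other change.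

**Route**

Step 1
Reactants: 1 5-bromo-2-hydroxybenzaldehyde
Product: 2 5-bromo-2-[(2-methylbut-3-yn-2-yl)oxy]benzaldehyde
Conditions: 3-chloro-3-methylbut-1-yne (1.3 equiv), DBU (1.4 equiv), CuCl2·2H2O (1 mol%), MeCN, 0 °C
Reagents that add atoms: 3-chloro-3-methylbut-1-yne, CC(C)(Cl)C#C
Why: Copper-catalysed O-propargylation of phenols with tertiary propargyl chlorides works best with acidic, electron-poor phenols such as this one, and at 0 °C neither propargyl Claisen rearrangement nor attack on the aldehyde is expected.

Step 2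
Reactants: 2 5-bromo-2-[(2-methylbut-3-yn-2-yl)oxy]benzaldehyde
Product: 3 5-bromo-2-[(2-methylbut-3-en-2-yl)oxy]benzaldehyde
Conditions: H2 (1 atm), Pd/CaCO3 poisoned with Pb(OAc)2 (Lindlar catalyst), quinoline, EtOAc, rt, stopped at one equivalent of H2
Reagents that add atoms: none
Why: Lindlar semihydrogenation should stop at the terminal alkene, and the poisoned catalyst is expected to leave the aryl bromide and the aldehyde untouched.

Step 3
Reactants: 3 5-bromo-2-[(2-methylbut-3-en-2-yl)oxy]benzaldehyde
Product: 4 4-bromo-2-ethenyl-1-[(2-methylbut-3-en-2-yl)oxy]benzene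
Conditions: Ph3PCH3Br, KOtBu, THF, 0 °C to rt
Reagents that add atoms: methyltriphenylphosphonium bromide, C[P+](c1ccccc1)(c1ccccc1)c1ccccc1.[Br-]
Why: Wittig methylenation of the aromatic aldehyde with the non-stabilised ylide should give the styrene, and the low temperature keeps the heat-sensitive aryl 1,1-dimethylallyl ether from Claisen rearrangement.

Step 4
Reactants: 4 4-bromo-2-ethenyl-1-[(2-methylbut-3-en-2-yl)oxy]benzene
Product: 7 {3-ethenyl-4-[(2-methylbut-3-en-2-yl)oxy]phenyl}boronic acid, via aryllithium 5 (not isolated), via lithium aryltriisopropoxyborate 6 (not isolated)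
Conditions: B(OiPr)3 (1.5 equiv), then n-BuLi (1.1 equiv) added slowly, THF/toluene, −78 °C; aq. NH4Cl, 0 °C
Reagents that add atoms: n-butyllithium, [Li]CCCC (lithium of 5 and 6 only); triisopropyl borate, CC(C)OB(OC(C)C)OC(C)C; water, O
Why: Bromine–lithium exchange at −78 °C is faster than addition of n-BuLi to the styrene or to the borate, the aryllithium is trapped at once by the borate already present (in situ quench borylation), and hydrolysis with NH4Cl frees the boronic acid without ionising the acid-labile tertiary allyl ether.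

Step 5
Reactants: 8 5,7-dihydroxy-4H-chromen-4-one
Product: 9 5,7-bis(prop-2-en-1-yloxy)-4H-chromen-4-one
Conditions: allyl bromide (3 equiv), K2CO3 (3 equiv), DMF, 60 °C
Reagents that add atoms: allyl bromide, C=CCBr
Why: Williamson etherification, in which the acidic 7-OH should react first and the carbonyl-chelated 5-OH follows with excess allyl bromide on warming.

Step 6
Reactants: 9 5,7-bis(prop-2-en-1-yloxy)-4H-chromen-4-one
Product: 10 5,7-dihydroxy-6,8-di(prop-2-en-1-yl)-4H-chromen-4-one
Conditions: PhNEt2, 200 °C, sealed tube, argon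
Reagents that add atoms: none
Why: In this double aromatic Claisen rearrangement the 7-allyl ether migrates to C8 (or C6) and the 5-allyl ether to C6 (or, if C6 is already taken, by Claisen then Cope rearrangement to C8), so every pathway should converge on the 6,8-diallyl compound.

Step 7
Reactants: 10 5,7-dihydroxy-6,8-di(prop-2-en-1-yl)-4H-chromen-4-one
Product: 11 5,7-bis(methoxymethoxy)-6,8-di(prop-2-en-1-yl)-4H-chromen-4-one
Conditions: NaH (2.5 equiv), MOMCl (2.5 equiv), DMF, 0 °C to rt
Reagents that add atoms: chloromethyl methyl ether, COCCl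
Why: Acetal (MOM) protection through the sodium phenoxides, with NaH in DMF chosen because the 5-OH is chelated and both hydroxyls are flanked by allyl groups; it removes the acidic protons that would deactivate the chromone toward conjugate addition.

Step 8
Reactants: 11 5,7-bis(methoxymethoxy)-6,8-di(prop-2-en-1-yl)-4H-chromen-4-one; 7 {3-ethenyl-4-[(2-methylbut-3-en-2-yl)oxy]phenyl}boronic acid
Product: 12 (2S)-5,7-bis(methoxymethoxy)-2-{3-ethenyl-4-[(2-methylbut-3-en-2-yl)oxy]phenyl}-6,8-di(prop-2-en-1-yl)-2,3-dihydro-4H-chromen-4-one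
Conditions: [Rh(OH)(cod)]2 (2.5 mol%), (S)-MeO-F12-BIPHEP (5.5 mol%), 7 (2 equiv), toluene/H2O (20:1), 40 °C
Reagents that add atoms: none
Why: In this rhodium-catalysed asymmetric 1,4-addition of an arylboronic acid to a chromone (Hayashi–Miyaura reaction), transmetalation gives an arylrhodium that inserts the C2=C3 bond on one enantioface within the chiral pocket of the electron-poor bisphosphine, which sets C2 as S; the base-free medium protonates the rhodium enolate without opening the flavanone, and isolated terminal alkenes are not expected to be carbometalated.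

Step 9
Reactants: 12 (2S)-5,7-bis(methoxymethoxy)-2-{3-ethenyl-4-[(2-methylbut-3-en-2-yl)oxy]phenyl}-6,8-di(prop-2-en-1-yl)-2,3-dihydro-4H-chromen-4-one
Product: 14 (2S)-2-(2,2-dimethyl-2H-chromen-6-yl)-5,7-bis(methoxymethoxy)-6,8-bis(3-methylbut-2-en-1-yl)-2,3-dihydro-4H-chromen-4-one, via ring-closed diallyl chromene 13 (not isolated)
Conditions: RuCl2(=CHPh)(H2IMes)(PCy3) (second-generation Grubbs catalyst, 5 mol%), CH2Cl2 (5 mM), 40 °C, argon sparge; then 2-methylbut-2-ene (large excess, 1:3 v/v with CH2Cl2), 35 °C, sealed vessel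
Reagents that add atoms: 2-methylbut-2-ene, CC=C(C)C
Why: The ruthenium carbene loads onto the styrene vinyl group on C3' of ring B, undergoes intramolecular [2+2] cycloaddition with the neighbouring 1,1-dimethylallyl ether on the C4' oxygen and cycloreverts (Chauvin mechanism) with loss of ethylene, which forms the C3=C4 double bond of the 2,2-dimethylpyran ring; the closest known reaction type is ring-closing metathesis of 2-(allyloxy)styrenes to 2H-chromenes, followed in the same flask by the standard cross-metathesis of allylarenes with 2-methylbut-2-ene to prenylarenes. The pyran ring closes as a six-membered ring by ring-closing olefin metathesis, and the new endocyclic olefin is necessarily cis. No stereocentre is formed, and C2 of the chromanone sees neither acid nor base and should keep its S configuration. The step needs chemoselectivity among four terminal olefins: ring closure must win over intermolecular metathesis, which the ortho relation of the two ring B olefins, the gem-dimethyl (Thorpe–Ingold) effect and high dilution should secure, while the allyl groups on C6 and C8 are meta to each other and too far from ring B to cyclise. 2-Methylbut-2-ene is added only after ring closure so that the styrene is not capped as a trisubstituted olefin; any allyl homodimers from the first stage should be cut back to prenyl groups by the excess trisubstituted olefin, and the cyclic cis olefin next to the quaternary carbon is not expected to reopen.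

Step 10
Reactants: 14 (2S)-2-(2,2-dimethyl-2H-chromen-6-yl)-5,7-bis(methoxymethoxy)-6,8-bis(3-methylbut-2-en-1-yl)-2,3-dihydro-4H-chromen-4-one
Product: 15 (2S)-2-(2,2-dimethyl-2H-chromen-6-yl)-5,7-dihydroxy-6,8-bis(3-methylbut-2-en-1-yl)-2,3-dihydro-4H-chromen-4-one
Conditions: 3 M aq. HCl/MeOH (1:5), 45 °C, short reaction time
Reagents that add atoms: none
Why: Acid-catalysed acetal cleavage (MOM removal) in methanol, in which the 5-O-MOM group is activated by the neighbouring carbonyl, C2 is not epimerised by mild acid, and a short reaction at moderate temperature should avoid cyclisation of the prenyl groups onto the freed phenols.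

**Compound list**

1 | 5-bromo-2-hydroxybenzaldehyde | O=Cc1cc(Br)ccc1O | starting material
2 | 5-bromo-2-[(2-methylbut-3-yn-2-yl)oxy]benzaldehyde | O=Cc1cc(Br)ccc1OC(C)(C)C#C | intermediate
3 | 5-bromo-2-[(2-methylbut-3-en-2-yl)oxy]benzaldehyde | O=Cc1cc(Br)ccc1OC(C)(C)C=C | intermediate
4 | 4-bromo-2-ethenyl-1-[(2-methylbut-3-en-2-yl)oxy]benzene | C=Cc1cc(Br)ccc1OC(C)(C)C=C | intermediate
5 | {3-ethenyl-4-[(2-methylbut-3-en-2-yl)oxy]phenyl}lithium | [Li]c1ccc(OC(C)(C)C=C)c(C=C)c1 | intermediate (not isolated)
6 | lithium {3-ethenyl-4-[(2-methylbut-3-en-2-yl)oxy]phenyl}tri(propan-2-yloxy)borate | [Li+].CC(C)O[B-](OC(C)C)(OC(C)C)c1ccc(OC(C)(C)C=C)c(C=C)c1 | intermediate (not isolated)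
7 | {3-ethenyl-4-[(2-methylbut-3-en-2-yl)oxy]phenyl}boronic acid | OB(O)c1ccc(OC(C)(C)C=C)c(C=C)c1 | intermediate
8 | 5,7-dihydroxy-4H-chromen-4-one | O=c1ccoc2cc(O)cc(O)c12 | starting material
9 | 5,7-bis(prop-2-en-1-yloxy)-4H-chromen-4-one | O=c1ccoc2cc(OCC=C)cc(OCC=C)c12 | intermediate
10 | 5,7-dihydroxy-6,8-di(prop-2-en-1-yl)-4H-chromen-4-one | O=c1ccoc2c(CC=C)c(O)c(CC=C)c(O)c12 | intermediate
11 | 5,7-bis(methoxymethoxy)-6,8-di(prop-2-en-1-yl)-4H-chromen-4-one | O=c1ccoc2c(CC=C)c(OCOC)c(CC=C)c(OCOC)c12 | intermediate
12 | (2S)-5,7-bis(methoxymethoxy)-2-{3-ethenyl-4-[(2-methylbut-3-en-2-yl)oxy]phenyl}-6,8-di(prop-2-en-1-yl)-2,3-dihydro-4H-chromen-4-one | C=CCc1c(OCOC)c(CC=C)c2c(c1OCOC)C(=O)C[C@@H](c1ccc(OC(C)(C)C=C)c(C=C)c1)O2 | intermediate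
13 | (2S)-2-(2,2-dimethyl-2H-chromen-6-yl)-5,7-bis(methoxymethoxy)-6,8-di(prop-2-en-1-yl)-2,3-dihydro-4H-chromen-4-one | C=CCc1c(OCOC)c(CC=C)c2c(c1OCOC)C(=O)C[C@@H](c1ccc3c(c1)C=CC(C)(C)O3)O2 | intermediate (not isolated)
14 | (2S)-2-(2,2-dimethyl-2H-chromen-6-yl)-5,7-bis(methoxymethoxy)-6,8-bis(3-methylbut-2-en-1-yl)-2,3-dihydro-4H-chromen-4-one | CC(C)=CCc1c(OCOC)c(CC=C(C)C)c2c(c1OCOC)C(=O)C[C@@H](c1ccc3c(c1)C=CC(C)(C)O3)O2 | intermediate
15 | (2S)-2-(2,2-dimethyl-2H-chromen-6-yl)-5,7-dihydroxy-6,8-bis(3-methylbut-2-en-1-yl)-2,3-dihydro-4H-chromen-4-one | CC(C)=CCc1c(O)c(CC=C(C)C)c2c(c1O)C(=O)C[C@@H](c1ccc3c(c1)C=CC(C)(C)O3)O2 | target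

**Summary**

Total step count: 10. Longest linear sequence: 7 steps (steps 1 to 4, then 8, 9 and 10).

Steps most likely to fail:

Step 9. Intermolecular metathesis of the allyl groups and ruthenium-hydride-induced migration of the allyl double bonds may compete with ring closure, and the flanked allyl groups may exchange incompletely, so that mixtures result. The fallback sets out from 11 and installs the prenyl groups before the ring B olefins are present. Cross-metathesis of 11 with 2-methylbut-2-ene (second-generation Grubbs catalyst, CH2Cl2, 35 °C) should give 5,7-bis(methoxymethoxy)-6,8-bis(3-methylbut-2-en-1-yl)-4H-chromen-4-one F1. Rhodium-catalysed addition of boronic acid 7 under the conditions of step 8 should give (2S)-5,7-bis(methoxymethoxy)-2-{3-ethenyl-4-[(2-methylbut-3-en-2-yl)oxy]phenyl}-6,8-bis(3-methylbut-2-en-1-yl)-2,3-dihydro-4H-chromen-4-one F2. Ring-closing metathesis of F2 alone (dilute CH2Cl2, 40 °C, argon sparge to remove ethylene), with the trisubstituted prenyl olefins as bystanders, comes back to the route at 14.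

Step 8. Slow turnover on the electron-rich, peri-substituted chromone may let protodeboronation of the boronic acid win, or facial selectivity may be poor. The fallback sets out from 11 and 7 and takes the stereochemistry from a kinetic resolution. Addition with the more active achiral diene complex [Rh(OH)(cod)]2 alone (dioxane/H2O, 40 °C) should give racemic 5,7-bis(methoxymethoxy)-2-{3-ethenyl-4-[(2-methylbut-3-en-2-yl)oxy]phenyl}-6,8-di(prop-2-en-1-yl)-2,3-dihydro-4H-chromen-4-one F3. Asymmetric transfer hydrogenation (RhCl(C5Me5)[(R,R)-TsDPEN] or its antipode, whichever consumes the 2R ketone, HCO2H/Et3N, EtOAc, rt, to just over half conversion) should reduce the 2R enantiomer to (2R,4R)-5,7-bis(methoxymethoxy)-2-{3-ethenyl-4-[(2-methylbut-3-en-2-yl)oxy]phenyl}-6,8-di(prop-2-en-1-yl)-3,4-dihydro-2H-chromen-4-ol F4. F4 is removed by chromatography, and the unreacted 2S ketone comes back to the route at 12.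

Step 10. Acid may promote cyclisation of a prenyl group onto the neighbouring freed phenol (chroman formation) or addition of methanol or HCl across the prenyl olefins during acetal cleavage. The fallback sets out from 13, isolated after the ring-closing stage of step 9 without adding 2-methylbut-2-ene, and moves the acid step ahead of prenyl formation. MOM cleavage at the diallyl stage (3 M aq. HCl/MeOH, 45 °C), where no trisubstituted olefin is present, should give (2S)-2-(2,2-dimethyl-2H-chromen-6-yl)-5,7-dihydroxy-6,8-di(prop-2-en-1-yl)-2,3-dihydro-4H-chromen-4-one F5. Cross-metathesis of the free bisphenol F5 with 2-methylbut-2-ene (second-generation Grubbs catalyst, CH2Cl2, 35 °C), which tolerates free phenols, comes back to the route at 15.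

**Further compounds**

F1 | step 9 | 5,7-bis(methoxymethoxy)-6,8-bis(3-methylbut-2-en-1-yl)-4H-chromen-4-one | O=c1ccoc2c(CC=C(C)C)c(OCOC)c(CC=C(C)C)c(OCOC)c12
F2 | step 9 | (2S)-5,7-bis(methoxymethoxy)-2-{3-ethenyl-4-[(2-methylbut-3-en-2-yl)oxy]phenyl}-6,8-bis(3-methylbut-2-en-1-yl)-2,3-dihydro-4H-chromen-4-one | CC(C)=CCc1c(OCOC)c(CC=C(C)C)c2c(c1OCOC)C(=O)C[C@@H](c1ccc(OC(C)(C)C=C)c(C=C)c1)O2
F3 | step 8 | racemic 5,7-bis(methoxymethoxy)-2-{3-ethenyl-4-[(2-methylbut-3-en-2-yl)oxy]phenyl}-6,8-di(prop-2-en-1-yl)-2,3-dihydro-4H-chromen-4-one | C=CCc1c(OCOC)c(CC=C)c2c(c1OCOC)C(=O)CC(c1ccc(OC(C)(C)C=C)c(C=C)c1)O2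
F4 | step 8 | (2R,4R)-5,7-bis(methoxymethoxy)-2-{3-ethenyl-4-[(2-methylbut-3-en-2-yl)oxy]phenyl}-6,8-di(prop-2-en-1-yl)-3,4-dihydro-2H-chromen-4-ol | C=CCc1c(OCOC)c(CC=C)c2c(c1OCOC)[C@H](O)C[C@H](c1ccc(OC(C)(C)C=C)c(C=C)c1)O2
F5 | step 10 | (2S)-2-(2,2-dimethyl-2H-chromen-6-yl)-5,7-dihydroxy-6,8-di(prop-2-en-1-yl)-2,3-dihydro-4H-chromen-4-one | C=CCc1c(O)c(CC=C)c2c(c1O)C(=O)C[C@@H](c1ccc3c(c1)C=CC(C)(C)O3)O2
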